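**Plan**
The target is 3-henicosyl-1H-pyrrole-2-carbaldehyde, an achiral pyrrole with ring atoms N1, C2 (bearing CHO), C3 (bearing the C21 chain), C4 and C5.
The retrosynthesis first cuts N1–C2 and N1–C5 (Paal–Knorr), which exposes a 1,4-dicarbonyl chain whose formyl carbon is kept as a dimethyl acetal.
In that chain C3 and C4 are both α-carbons of carbonyl groups, two enol carbons of the same donor polarity, so C3–C4 is cut as an anodic oxidative union of an enol silane (C2=C3) with ethyl vinyl ether (C4=C5).
The last cut, C2–C3, is an acyl substitution of the Weinreb amide of dimethoxyacetic acid (C2 and the formyl carbon) by a docosyl Grignard reagent (C3 and the chain).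
Forward, the chain is joined at C2–C3 (step 2) and at C3–C4 (step 4), and the only ring closes last with ammonia, the aldehyde being unmasked in the same flask (step 5).
The target has no stereocentre: the enol silane geometry is irrelevant and the two sp3 centres made in step 4 vanish on aromatisation.

Key step: step 4

Remark: the enol silane is drawn as the Z isomer expected from enolisation in THF–DMPU; any E isomer would give the same coupling product and would be carried along.

**Step 1**
Reactants: 1 methyl 2,2-dimethoxyacetate
Product: 2 N,2,2-trimethoxy-N-methylacetamide (the Weinreb amide of dimethoxyacetic acid)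
Conditions: MeNH(OMe)·HCl (1.5 equiv), i-PrMgCl (3 equiv), THF, −20 → 0 °C; aq NH4Cl
Reagents that add atoms: N,O-dimethylhydroxylamine hydrochloride, `CNOC.Cl`
Why: Weinreb amide formation from an ester, in which the chloromagnesium amide made in the flask displaces methoxide from the activated α,α-dialkoxy ester and the acetal is inert to the basic medium.

**Step 2**
Reactants: 3 1-bromodocosane; 2 N,2,2-trimethoxy-N-methylacetamide
Product: 5 1,1-dimethoxytetracosan-2-one, via docosylmagnesium bromide 4 (not isolated)
Conditions: Mg, I2 (cat.), THF, 50 °C; then 2, THF, 0 → 25 °C; aq NH4Cl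
Reagents that add atoms: magnesium, `[Mg]` (its atom stays only in intermediate 4)
Why: Weinreb ketone synthesis, in which the Grignard reagent adds once and the chelated tetrahedral magnesium adduct holds until the quench, so no tertiary alcohol should form; the acetal is inert and working at or above 0 °C keeps the long-chain reagent in solution.

**Step 3**
Reactants: 5 1,1-dimethoxytetracosan-2-one; 6 tert-butylchlorodimethylsilane
Product: 8 tert-butyl{[(2Z)-1,1-dimethoxytetracos-2-en-2-yl]oxy}dimethylsilane, via lithium (Z)-1,1-dimethoxytetracos-2-en-2-olate 7 (not isolated)
Conditions: LiN(i-Pr)2 (1.2 equiv), THF–DMPU (4:1), −78 °C (5 added slowly in THF); then 6, −78 °C → rt; cold aq NaHCO3 work-up, Et3N-washed silica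
Reagents that add atoms: LiN(i-Pr)2, `[Li+].CC(C)[N-]C(C)C` (lithium stays only in intermediate 7)
Why: Kinetic enolisation and O-silylation, in which only the C3 methylene is deprotonated (the hindered acetal C–H is not), the polar co-solvent favours the Z enolate, and the absence of any Lewis acid avoids ionisation of the acetal next to the new enol ether.

**Step 4**
Reactants: 8 tert-butyl{[(2Z)-1,1-dimethoxytetracos-2-en-2-yl]oxy}dimethylsilane; 9 ethyl vinyl ether
Product: 10 5-ethoxy-3-henicosyl-1,1,5-trimethoxypentan-2-one (mixture of the stereoisomers at C3 and C5)
Conditions: graphite anode, Pt cathode, undivided cell, constant current at low current density (about 2.2 F per mol), LiClO4 (0.1 M), MeOH–CH2Cl2 (1:4), 2,6-lutidine (4 equiv), 9 (20 equiv), 0 °C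
Reagents that add atoms: methanol, `CO`
Why: Proposed new method: one-electron oxidation of the trisubstituted enol silane 8, expected to be easier than that of the monosubstituted vinyl ether, gives a radical cation that loses its silyl group to methanol and leaves an electrophilic α-keto radical at C3; this adds to the CH2 terminus of the vinyl ether, the α-ethoxyalkyl radical is oxidised to an oxocarbenium ion that methanol traps as the mixed acetal, and methanol is reduced to H2 at the cathode. The closest known reactions are the oxidative addition of silyl enol ethers to ethyl vinyl ether with (NH4)2Ce(NO3)6 (tetravalent cerium) in methanol, which gives the same kind of 4-oxo acetal, and intramolecular anodic couplings of silyl enol ethers with enol ethers in this electrolyte; the intermolecular anodic version is untested. No ring closes. The two new stereocentres (C3 and C5) form without control, which does not matter because both become sp2 ring carbons in step 5. The step needs cross-coupling over homo-coupling and C–C bond formation ahead of methanol capture at C3; the polarity match between the electron-poor radical and the large excess of electron-rich vinyl ether, the low methanol content, the 2,6-lutidine buffer and the low current density are meant to secure this. Regiochemistry is set by the substrate, since 8 is a single regioisomer with the chain on the reacting carbon and attack at CH2 of the vinyl ether gives the oxygen-stabilised radical.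

**Step 5**
Reactants: 10 5-ethoxy-3-henicosyl-1,1,5-trimethoxypentan-2-one
Product: 13 3-henicosyl-1H-pyrrole-2-carbaldehyde, via 3-henicosyl-5,5-dimethoxy-4-oxopentanal 11 (not isolated), via 2-(dimethoxymethyl)-3-henicosyl-1H-pyrrole 12 (not isolated)
Conditions: NH4OAc (10 equiv), AcOH–THF–H2O (2:2:1), 60 °C
Reagents that add atoms: ammonium acetate, `CC(=O)[O-].[NH4+]`; water, `O`
Why: Paal–Knorr pyrrole synthesis with acetal hydrolysis in the same flask, in which aqueous acetic acid unmasks the ordinary C5 acetal while the α-keto acetal holds, ammonia condenses with the aldehyde and the ketone and water loss aromatises the ring (erasing both sp3 centres), and the acetal, now activated by the pyrrole, is cleaved by water to the acid-stable 2-formylpyrrole.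

**Compound list**
1 | methyl 2,2-dimethoxyacetate | `COC(OC)C(=O)OC` | starting material
2 | N,2,2-trimethoxy-N-methylacetamide | `COC(OC)C(=O)N(C)OC` | intermediate
3 | 1-bromodocosane | `CCCCCCCCCCCCCCCCCCCCCCBr` | starting material
4 | docosylmagnesium bromide | `CCCCCCCCCCCCCCCCCCCCCC[Mg]Br` | intermediate
5 | 1,1-dimethoxytetracosan-2-one | `CCCCCCCCCCCCCCCCCCCCCCC(=O)C(OC)OC` | intermediate
6 | tert-butylchlorodimethylsilane | `CC(C)(C)[Si](C)(C)Cl` | starting material
7 | lithium (Z)-1,1-dimethoxytetracos-2-en-2-olate | `CCCCCCCCCCCCCCCCCCCCC/C=C(/C(OC)OC)[O-].[Li+]` | intermediate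
8 | tert-butyl{[(2Z)-1,1-dimethoxytetracos-2-en-2-yl]oxy}dimethylsilane | `CCCCCCCCCCCCCCCCCCCCC/C=C(/C(OC)OC)O[Si](C)(C)C(C)(C)C` | intermediate
9 | ethyl vinyl ether | `C=COCC` | starting material
10 | 5-ethoxy-3-henicosyl-1,1,5-trimethoxypentan-2-one (mixture of stereoisomers at C3 and C5) | `CCCCCCCCCCCCCCCCCCCCCC(CC(OC)OCC)C(=O)C(OC)OC` | intermediate
11 | 3-henicosyl-5,5-dimethoxy-4-oxopentanal (racemic) | `CCCCCCCCCCCCCCCCCCCCCC(CC=O)C(=O)C(OC)OC` | intermediate
12 | 2-(dimethoxymethyl)-3-henicosyl-1H-pyrrole | `CCCCCCCCCCCCCCCCCCCCCc1cc[nH]c1C(OC)OC` | intermediate
13 | 3-henicosyl-1H-pyrrole-2-carbaldehyde | `CCCCCCCCCCCCCCCCCCCCCc1cc[nH]c1C=O` | target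

Total step count: 5. Longest linear sequence: 5 steps (1 → 2 → 5 → 8 → 10 → 13).

**Steps most likely to fail**

1. Step 4. The anode may oxidise the vinyl ether in competition, methanol may capture the radical cation at C3 before the C–C bond forms (α-methoxylation), or the α-keto radicals may homo-couple. The fallback makes the C3–C4 bond by polar chemistry and sets out from 5. Ketone 5 is deprotonated as in step 3 (LiN(i-Pr)2, THF, −78 °C) and enolate 7 is alkylated with allyl bromide (DMPU, −78 °C → rt) to give 3-henicosyl-1,1-dimethoxyhex-5-en-2-one F1. Lemieux–Johnson cleavage of the terminal alkene (OsO4 cat., NaIO4, 2,6-lutidine, dioxane–H2O, rt) should give keto aldehyde 11, here isolated. The fallback comes back to the route at 11, which is taken through the conditions of step 5 to 13.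

2. Step 5. In acid the pyrrolyl acetal may ionise and be captured by the free C5 position of a second pyrrole (oligomerisation), or the α-keto acetal may be lost before the ring closes. The fallback sets out from 10, runs the three events separately and closes the ring without acid. Compound 10 is hydrolysed only at C5 (aqueous oxalic acid, THF, rt) and keto aldehyde 11 is isolated. Compound 11 is condensed with (NH4)2CO3 in MeOH–THF at 50 °C, a base-buffered Paal–Knorr closure, and pyrrole acetal 12 is isolated over basic alumina. Compound 12 is then added slowly to a stirred two-phase mixture of CH2Cl2 and aqueous citric acid, so that it is hydrolysed at high dilution, and the fallback comes back to the route at 13. No compound outside the list is made (F0).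

3. Step 2. Wurtz homo-coupling during magnesium insertion and precipitation of the waxy C22 reagent may leave amide 2 unconsumed. The fallback sets out from 2 and brings the chain in as a soluble lithium acetylide. 1-Bromoicosane and LiC≡CH·H2NCH2CH2NH2 (DMSO–THF, rt) should give docos-1-yne F2. Deprotonation with n-BuLi (THF, −20 °C) gives lithium docos-1-yn-1-ide F3, which is added to 2 (THF, −20 → 0 °C; aq NH4Cl) to give 1,1-dimethoxytetracos-3-yn-2-one F4. Hydrogenation of the triple bond (H2, Pd/C, EtOAc, rt) comes back to the route at 5.

**Further compounds**
F1 | step 4 | 3-henicosyl-1,1-dimethoxyhex-5-en-2-one (racemic) | `CCCCCCCCCCCCCCCCCCCCCC(CC=C)C(=O)C(OC)OC`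
F0 | step 5 | none | none
F2 | step 2 | docos-1-yne | `CCCCCCCCCCCCCCCCCCCCC#C`
F3 | step 2 | lithium docos-1-yn-1-ide | `CCCCCCCCCCCCCCCCCCCCC#[C-].[Li+]`
F4 | step 2 | 1,1-dimethoxytetracos-3-yn-2-one | `CCCCCCCCCCCCCCCCCCCCC#CC(=O)C(OC)OC`
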